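**Plan**

- Retrosynthesis: the C5 ester and the terminal OH (from a C–B bond) are cut first. One retro-step then cuts C1–CH3, the ketone–vinyl bond and the ring bond C1–C8a (retro-Wolff). Last come C3=C4 (metathesis), C1–C2 (Carroll rearrangement) and the cyclohexane ring (Diels–Alder).
- Enabling feature: C1 of the cyclohexene (C1, C2, C3, C4, C4a, C8a) is a ring carbon that carries an out-of-ring C=O and sits next to ring-fusion C8a. This is the retron of a Wolff contraction, so the cyclohexene comes from a cyclohept-4-enone made of the same six atoms plus that carbonyl carbon, inserted between C1 and C8a.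
- Forward: Diels–Alder builds the oxygenated cyclohexane; Carroll rearrangement and ring-closing metathesis build the fused cycloheptenone; diazo transfer and photolysis contract it. The ketene is captured in the same flask by vinyllithium and the enolate is methylated, then the ester is attached and the C–B bond oxidised.
- Stereochemistry: the sec-butyl centre is bought. C8 and C8a come from the oxazolidinone dienophile, C5 and C6 from OH-directed osmylation, C4a from equilibration of an aldehyde. C2 comes by chirality transfer from a CBS-set carbinol, and C1 by methylation anti to the sec-butyl group.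

Key step: step 18

Locants: the decalin numbering of the target is used throughout (C1 quaternary, C2 sec-butyl, C3=C4, C4a, C5 O-acyl, C6 OH, C7, C8 methyl, C8a); β is the face of H-4a, α the opposite face.
Assumption: (R)-2-methylbutan-1-ol, (2E)-penta-2,4-dien-1-ol and (E)-3-methylglutaconic acid are catalogue compounds and are bought.

Step 1
Reactants: 1 (R)-4-benzyloxazolidin-2-one; 2 (E)-but-2-enoyl chloride
Product: 3 (R)-4-benzyl-3-[(E)-but-2-enoyl]oxazolidin-2-one
Conditions: n-BuLi, THF, −78 °C; then 2, −78 to 0 °C
Reagents that add atoms: none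
Why: N-acylation of the lithiated oxazolidinone gives the imide dienophile and creates no stereocentre.

Step 2
Reactants: 4 (2E)-penta-2,4-dien-1-ol
Product: 5 tert-butyl(dimethyl)[(2E)-penta-2,4-dien-1-yloxy]silane
Conditions: TBSCl, imidazole, CH2Cl2, 0 °C to rt
Reagents that add atoms: tert-butyldimethylsilyl chloride, CC(C)(C)[Si](C)(C)Cl
Why: Standard silylation of a primary alcohol gives a diene ether that should tolerate the aluminium Lewis acid of step 3.

Step 3
Reactants: 3 imide; 5 silyloxy diene
Product: 6 Diels–Alder adduct (cyclohex-3-ene with the C8a imide carbonyl β, C4a CH2OTBS β and C8 methyl α)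
Conditions: Et2AlCl (1.4 equiv), 5 (3 equiv), CH2Cl2, −30 °C
Reagents that add atoms: none
Why: Oxazolidinone-auxiliary Diels–Alder reaction in which the benzyl group of the Al-chelated s-cis imide shields the Cα-Si face, so the diene should add to Cα-Re with ortho regiochemistry and endo topology, setting C8a and C8 (trans, from the E-dienophile) in the absolute sense of the target and C4a cis to the acyl group (corrected in step 8).

Step 4
Reactants: 6 Diels–Alder adduct
Product: 7 Weinreb amide (N-methoxy-N-methyl amide at C8a, CH2OTBS at C4a)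
Conditions: MeNH(OMe)·HCl, AlMe3, CH2Cl2, 0 °C to rt
Reagents that add atoms: N,O-dimethylhydroxylamine hydrochloride, CNOC.Cl
Why: Aluminium-amide transamidation of the N-acyloxazolidinone (exocyclic cleavage) gives the Weinreb amide, chosen because it should not lactonise onto the cis CH2OH freed in step 5 and no stereocentre is touched.

Step 5
Reactants: 7 Weinreb amide silyl ether
Product: 8 homoallylic alcohol (C4a CH2OH)
Conditions: HF·pyridine, pyridine, THF, 0 °C to rt
Reagents that add atoms: none
Why: Fluoride desilylation under weakly acidic conditions avoids an alkoxide that could attack the neighbouring amide.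

Step 6
Reactants: 8 homoallylic alcohol
Product: 9 triol (C5 OH β, C6 OH β, C4a CH2OH β)
Conditions: OsO4 (1.05 equiv), TMEDA (1.1 equiv), CH2Cl2, −78 °C; then aq. Na2SO3, THF, rt
Reagents that add atoms: osmium tetroxide, O=[Os](=O)(=O)=O
Why: Hydrogen-bond-directed osmylation, in which the pseudoaxial CH2OH on C4a binds the OsO4·TMEDA complex and should deliver both oxygens to the alkene face syn to it, setting C5 and C6 (both O β, cis to the C8a carbonyl).

Step 7
Reactants: 9 triol
Product: 10 C5,C6-acetonide with free C4a CH2OH
Conditions: 2,2-dimethoxypropane, PPTS (cat.), acetone, rt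
Reagents that add atoms: 2,2-dimethoxypropane, COC(C)(C)OC
Why: Thermodynamic acetalisation, where the cis-1,2-diol should give the five-membered dioxolane in preference to a 1,3-dioxane with the primary OH.

Step 8
Reactants: 10 acetonide alcohol
Product: 12 C4a-α aldehyde (equatorial), via C4a-β aldehyde 11 (not isolated)
Conditions: Dess–Martin periodinane, NaHCO3, CH2Cl2, 0 °C to rt; filter; then DBU (0.3 equiv), CH2Cl2, rt
Reagents that add atoms: none
Why: Dess–Martin oxidation then base equilibration of the α-centre, in which the axial formyl group of 11 (1,3-diaxial to the C6–O bond) should epimerise through the enolate to the equatorial aldehyde and so set C4a trans to C8a, while β-elimination is disfavoured because the C5–O bond is equatorial and part of the acetal ring.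

Step 9
Reactants: 12 C4a-α aldehyde
Product: 13 C4a-vinyl Weinreb amide
Conditions: Ph3PCH3Br, KHMDS, THF, −78 to 0 °C
Reagents that add atoms: methyltriphenylphosphonium bromide, C[P+](c1ccccc1)(c1ccccc1)c1ccccc1.[Br-]
Why: Wittig methylenation, which cannot erode C4a because that centre is already in its thermodynamic configuration.

Step 10
Reactants: 13 vinyl Weinreb amide
Product: 14 methyl ketone (acetyl group on C8a)
Conditions: MeMgBr (3 equiv), THF, 0 °C to rt; aq. NH4Cl
Reagents that add atoms: methylmagnesium bromide, C[Mg]Br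
Why: Weinreb ketone synthesis, in which the magnesium chelate stops after one addition and releases the methyl ketone on work-up.

Step 11
Reactants: 15 (R)-2-methylbutan-1-ol
Product: 17 (R,E)-5-methylhept-3-en-2-one, via (R)-2-methylbutanal 16 (not isolated)
Conditions: (COCl)2, DMSO, Et3N, CH2Cl2, −78 °C; then Ph3P=CHC(O)CH3, −78 °C to rt
Reagents that add atoms: 1-(triphenylphosphoranylidene)propan-2-one, CC(=O)C=P(c1ccccc1)(c1ccccc1)c1ccccc1
Why: Swern oxidation with in situ Wittig olefination by the stabilised ylide (E-selective) avoids isolating the volatile, epimerisable α-branched aldehyde.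

Step 12
Reactants: 17 enone
Product: 18 (2R,3E,5R)-5-methylhept-3-en-2-ol
Conditions: (S)-2-methyl-CBS-oxazaborolidine (15 mol%), BH3·SMe2, THF, −30 °C; MeOH quench
Reagents that add atoms: none
Why: Corey–Bakshi–Shibata reduction, in which the alkenyl group acts as the large substituent so the (S)-catalyst should deliver hydride to give the (R)-carbinol (reagent control, 1,2-reduction).

Step 13
Reactants: 18 allylic alcohol
Product: 19 (2R,3E,5R)-5-methylhept-3-en-2-yl 1H-imidazole-1-carboxylate
Conditions: 1,1'-carbonyldiimidazole, CH2Cl2, rt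
Reagents that add atoms: 1,1'-carbonyldiimidazole, O=C(n1ccnc1)n1ccnc1
Why: Acyl transfer from carbonyldiimidazole to the secondary alcohol gives the stable alkoxycarbonylimidazole without touching a stereocentre.

Step 14
Reactants: 14 methyl ketone; 19 imidazole carboxylate
Product: 20 β-keto ester (C8a–CO–CH2–CO2–allyl)
Conditions: LiHMDS (2.2 equiv), THF, −78 °C; then 19, BF3·OEt2, −78 °C to rt
Reagents that add atoms: none
Why: Kinetic deprotonation at the methyl group rather than the C8a methine, followed by BF3-promoted C-acylation of the lithium enolate by the alkoxycarbonylimidazole (Claisen-type acylation), should give the β-keto ester.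

Step 15
Reactants: 20 β-keto ester
Product: 22 dienyl ketone (C8a–CO–CH2–C2H(sec-butyl)–CH=CH–CH3), via β-keto acid 21 (not isolated)
Conditions: o-xylene, 150 °C, sealed tube
Reagents that add atoms: none
Why: Carroll rearrangement (decarboxylative Claisen), in which the enol passes through a chair transition state with the carbinol methyl equatorial, so the (R)-carbinol centre should be transferred suprafacially to C2 as the C1–C2 bond forms, after which the β-keto acid loses CO2.

Step 16
Reactants: 22 dienyl ketone
Product: 23 trans-fused cyclohept-4-enone (ring C9, C1, C2, C3=C4, C4a, C8a)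
Conditions: Grubbs second-generation catalyst (5 mol%), CH2Cl2 (5 mM), 40 °C
Reagents that add atoms: none
Why: Ring-closing metathesis of the vinyl and propenyl groups should close the seven-membered ring with a cis C3=C4 bond and loss of propene, touching no stereocentre.

Step 17
Reactants: 23 cycloheptenone
Product: 25 2-diazo ketone (diazo group on C1), via trifluoroacetyl ketone 24 (not isolated)
Conditions: LiHMDS, THF, −78 °C; CF3CO2CH2CF3; then MsN3, Et3N, H2O, MeCN, rt
Reagents that add atoms: methanesulfonyl azide, CS(=O)(=O)N=[N+]=[N-]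
Why: Detrifluoroacetylative diazo transfer, in which LiHMDS should deprotonate the C1 methylene in preference to the C8a methine and only the enolisable trifluoroacetyl ketone so formed can accept the diazo group.

Step 18
Reactants: 25 2-diazo ketone
Product: 28 vinyl ketone (decalin with C1 methyl β and C1 acryloyl α), via ketene 26 (not isolated), via lithium enolate 27 (not isolated)
Conditions: hν (365 nm), THF, −78 °C; then vinyllithium (1.05 equiv), −78 °C; then MeI (5 equiv), DMPU, −78 to 0 °C
Reagents that add atoms: vinyllithium, [Li]C=C; iodomethane, CI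
Why: Proposed new method: irradiation of the s-cis-locked cyclic 2-diazo ketone expels N2 and the ring bond C8a–C(=O) shifts to the diazo carbon C1 with retention at C8a (Wolff rearrangement), so the seven-membered ring contracts to the cyclohexene and the old ring carbonyl carbon becomes the exocyclic ketene carbon on C1; vinyllithium then adds to that ketene carbon to give lithium enolate 27 regiospecifically, and MeI alkylates it at C1. The closest known reaction types are the photochemical Wolff ring contraction of 2-diazocycloalkanones with capture of the ketene by a nucleophile, and the addition of organolithiums to dialkylketenes to give ketone enolates that are C-alkylated; what is new is their combination in one flask on a ring-contracted ketene. The six-membered ring is not closed by a cyclisation but arises by a 1,2-shift (ring contraction from seven to six) within the existing ring. C2, C4a and C8a are carried through unchanged, and the new quaternary C1 is set by substrate control: allylic strain holds the C2 sec-butyl group pseudoaxial on the α face of the exocyclic enolate, so MeI should attack the β face and place the methyl group trans to the sec-butyl group. The step needs the Wolff shift to beat 1,2-hydride shift or carbene insertion (direct photolysis at −78 °C without metal), a single addition of vinyllithium (the ketene is far more electrophilic than the enolate or the product; 1.05 equiv at −78 °C) and C- over O-methylation (lithium enolate, MeI, DMPU).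

Step 19
Reactants: 28 vinyl ketone
Product: 29 β-boryl ketone (C1–CO–CH2CH2–Bpin)
Conditions: B2pin2 (1.1 equiv), CuCl (5 mol%), Xantphos (5 mol%), NaOtBu (10 mol%), MeOH (2 equiv), THF, rt
Reagents that add atoms: bis(pinacolato)diboron, CC1(C)OB(OC1(C)C)B1OC(C)(C)C(C)(C)O1
Why: Copper-catalysed conjugate borylation of the enone, in which only the unhindered vinyl ketone terminus should react and the C–B bond serves as a masked primary hydroxyl.

Step 20
Reactants: 29 β-boryl ketone acetonide
Product: 30 C5,C6-diol
Conditions: AcOH/H2O/THF (3:1:1), 40 °C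
Reagents that add atoms: none
Why: Acid hydrolysis of the isopropylidene acetal, to which the pinacol boronate, the ketone and the ring alkene should be stable.

Step 21
Reactants: 31 (E)-3-methylglutaconic acid
Product: 32 (2E)-5-methoxy-3-methyl-5-oxopent-2-enoic acid
Conditions: MeOH, TMSCl (cat.), 0 °C to rt
Reagents that add atoms: methanol, CO
Why: Fischer esterification is much faster at the non-conjugated carboxyl than at the conjugated one, which should give the half ester with the free α,β-unsaturated acid and leave the E geometry untouched.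

Step 22
Reactants: 30 diol; 32 half ester acid
Product: 33 C5 ester with free C6 OH and intact Bpin
Conditions: DIC (1.2 equiv), DMAP (0.1 equiv), CH2Cl2, −20 to 0 °C
Reagents that add atoms: none
Why: Steglich esterification, in which the equatorial C5–OH should react in preference to the axial C6–OH (shielded by the syn-axial H-4a and H-8) and the low temperature limits acyl migration and isomerisation of the glutaconate.

Step 23
Reactants: 33 boronate ester
Product: 34 tandyukisin B
Conditions: NaBO3·4H2O, THF/H2O (pH 7 phosphate buffer), 0 °C to rt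
Reagents that add atoms: sodium perborate, [Na+].[O-]OB=O
Why: Oxidation of the alkylboronate (1,2-shift of carbon from boron to oxygen) should unmask the primary alcohol under near-neutral conditions that leave both esters and the β-hydroxy ketone intact.

**Compound list**

1 | (R)-4-benzyloxazolidin-2-one | O=C1N[C@H](Cc2ccccc2)CO1 | starting material
2 | (E)-but-2-enoyl chloride | C/C=C/C(Cl)=O | starting material
3 | (R)-4-benzyl-3-[(E)-but-2-enoyl]oxazolidin-2-one | C/C=C/C(=O)N1[C@H](Cc2ccccc2)COC1=O | intermediate
4 | (2E)-penta-2,4-dien-1-ol | OC/C=C/C=C | starting material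
5 | tert-butyl(dimethyl)[(2E)-penta-2,4-dien-1-yloxy]silane | C=C/C=C/CO[Si](C)(C)C(C)(C)C | intermediate
6 | Diels–Alder adduct: N-acyloxazolidinone of 2-(TBSO-methyl)-6-methylcyclohex-3-ene-1-carboxylic acid, 1,2-cis, 1,6-trans (C8a acyl β, C4a CH2OTBS β, C8 CH3 α) | O=C(N1[C@H](Cc2ccccc2)COC1=O)[C@@H]1[C@H](CO[Si](C)(C)C(C)(C)C)C=CC[C@H]1C | intermediate
7 | Weinreb amide of the same acid (CH2OTBS cis to the amide, CH3 trans) | CON(C)C(=O)[C@@H]1[C@H](CO[Si](C)(C)C(C)(C)C)C=CC[C@H]1C | intermediate
8 | desilylated Weinreb amide (C4a CH2OH β) | CON(C)C(=O)[C@@H]1[C@H](CO)C=CC[C@H]1C | intermediate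
9 | triol: C5 OH β, C6 OH β, C4a CH2OH β, C8a amide β, C8 CH3 α | CON(C)C(=O)[C@@H]1[C@H](CO)[C@H](O)[C@H](O)C[C@H]1C | intermediate
10 | C5,C6-O-isopropylidene derivative of 9 with free CH2OH | CON(C)C(=O)[C@@H]1[C@H](CO)[C@@H]2OC(C)(C)O[C@@H]2C[C@H]1C | intermediate
11 | C4a-β (axial) aldehyde | CON(C)C(=O)[C@@H]1[C@H](C=O)[C@@H]2OC(C)(C)O[C@@H]2C[C@H]1C | intermediate
12 | C4a-α (equatorial) aldehyde, trans to the C8a amide | CON(C)C(=O)[C@@H]1[C@@H](C=O)[C@@H]2OC(C)(C)O[C@@H]2C[C@H]1C | intermediate
13 | C4a-vinyl Weinreb amide | CON(C)C(=O)[C@@H]1[C@@H](C=C)[C@@H]2OC(C)(C)O[C@@H]2C[C@H]1C | intermediate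
14 | methyl ketone: C8a acetyl β, C4a vinyl α, C8 CH3 α, C5,C6 acetonide β | CC(=O)[C@@H]1[C@@H](C=C)[C@@H]2OC(C)(C)O[C@@H]2C[C@H]1C | intermediate
15 | (R)-2-methylbutan-1-ol | CC[C@@H](C)CO | starting material
16 | (R)-2-methylbutanal | CC[C@@H](C)C=O | intermediate
17 | (R,E)-5-methylhept-3-en-2-one | CC[C@@H](C)/C=C/C(C)=O | intermediate
18 | (2R,3E,5R)-5-methylhept-3-en-2-ol | CC[C@@H](C)/C=C/[C@@H](C)O | intermediate
19 | (2R,3E,5R)-5-methylhept-3-en-2-yl 1H-imidazole-1-carboxylate | CC[C@@H](C)/C=C/[C@@H](C)OC(=O)n1ccnc1 | intermediate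
20 | β-keto ester of 14 with the allylic alcohol 18 | CC[C@@H](C)/C=C/[C@@H](C)OC(=O)CC(=O)[C@@H]1[C@@H](C=C)[C@@H]2OC(C)(C)O[C@@H]2C[C@H]1C | intermediate
21 | β-keto acid after [3,3] shift (C1 carboxyl, C2 set) | CC[C@@H](C)[C@@H](/C=C/C)C(C(=O)O)C(=O)[C@@H]1[C@@H](C=C)[C@@H]2OC(C)(C)O[C@@H]2C[C@H]1C | intermediate
22 | dienyl ketone: C8a–CO–CH2–C2H(sec-butyl)–(E)-CH=CH–CH3, C4a vinyl | CC[C@@H](C)[C@@H](/C=C/C)CC(=O)[C@@H]1[C@@H](C=C)[C@@H]2OC(C)(C)O[C@@H]2C[C@H]1C | intermediate
23 | trans-fused bicyclic cyclohept-4-enone (ketone between C1 and C8a, sec-butyl on C2 α) | CC[C@@H](C)[C@H]1C=C[C@H]2[C@@H]3OC(C)(C)O[C@@H]3C[C@@H](C)[C@@H]2C(=O)C1 | intermediate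
24 | C1-trifluoroacetyl derivative of 23 | CC[C@@H](C)[C@H]1C=C[C@H]2[C@@H]3OC(C)(C)O[C@@H]3C[C@@H](C)[C@@H]2C(=O)C1C(=O)C(F)(F)F | intermediate
25 | 2-diazo ketone (diazo on C1) | CC[C@@H](C)[C@H]1C=C[C@H]2[C@@H]3OC(C)(C)O[C@@H]3C[C@@H](C)[C@@H]2C(=O)C1=[N+]=[N-] | intermediate
26 | ring-contracted ketene (C1=C=O on the octalin) | CC[C@@H](C)[C@H]1C=C[C@H]2[C@@H]3OC(C)(C)O[C@@H]3C[C@@H](C)[C@@H]2C1=C=O | intermediate
27 | lithium enolate (C1=C(OLi)–CH=CH2) | CC[C@@H](C)[C@H]1C=C[C@H]2[C@@H]3OC(C)(C)O[C@@H]3C[C@@H](C)[C@@H]2C1=C(O[Li])C=C | intermediate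
28 | vinyl ketone: trans-octalin with C1 CH3 β, C1 acryloyl α, C2 sec-butyl α, C5,C6 acetonide β, C8 CH3 α | CC[C@@H](C)[C@H]1C=C[C@H]2[C@@H]3OC(C)(C)O[C@@H]3C[C@@H](C)[C@@H]2[C@@]1(C)C(=O)C=C | intermediate
29 | β-(pinacolboryl) ketone acetonide | CC[C@@H](C)[C@H]1C=C[C@H]2[C@@H]3OC(C)(C)O[C@@H]3C[C@@H](C)[C@@H]2[C@@]1(C)C(=O)CCB1OC(C)(C)C(C)(C)O1 | intermediate
30 | β-(pinacolboryl) ketone C5,C6-diol | CC[C@@H](C)[C@H]1C=C[C@H]2[C@H](O)[C@H](O)C[C@@H](C)[C@@H]2[C@@]1(C)C(=O)CCB1OC(C)(C)C(C)(C)O1 | intermediate
31 | (E)-3-methylglutaconic acid ((2E)-3-methylpent-2-enedioic acid) | OC(=O)/C=C(\C)CC(=O)O | starting material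
32 | (2E)-5-methoxy-3-methyl-5-oxopent-2-enoic acid | OC(=O)/C=C(\C)CC(=O)OC | intermediate
33 | C5 (E)-3-methylglutaconate ester with free C6 OH and Bpin side chain | CC[C@@H](C)[C@H]1C=C[C@H]2[C@H](OC(=O)/C=C(\C)CC(=O)OC)[C@H](O)C[C@@H](C)[C@@H]2[C@@]1(C)C(=O)CCB1OC(C)(C)C(C)(C)O1 | intermediate
34 | tandyukisin B | CC[C@@H](C)[C@H]1C=C[C@H]2[C@H](OC(=O)/C=C(\C)CC(=O)OC)[C@H](O)C[C@@H](C)[C@@H]2[C@@]1(C)C(=O)CCO | target

**Step count and risks**

Total step count: 23. Longest linear sequence: 18 steps (steps 1, 3–10, 14–20, 22, 23).

Steps most likely to fail: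

1. Step 18 (Proposed new method). The ketene may dimerise before capture, a second vinyllithium may add to the product enone, the carbene may undergo 1,2-hydride shift instead of the Wolff shift, or methylation may occur on oxygen or with poor facial selectivity. The fallback uses known chemistry and sets out from 25. Photolysis in THF–water should give the ring-contracted carboxylic acid F1 (classical Wolff contraction with capture by water). Its dianion (LDA 2.2 equiv, THF/DMPU) is methylated with MeI anti to the sec-butyl group to give the quaternary acid F2. Treatment of F2 with vinyllithium (3 equiv, THF, 0 °C; ketone synthesis from a lithium carboxylate) gives vinyl ketone 28, where the route is rejoined.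

2. Step 6. The hydrogen-bond direction may be lost, so that osmylation occurs anti to the pseudoaxial CH2OH, or the hydroxy amide may lactonise during work-up. The fallback sets out from silyl ether 7 and reverses the facial logic. Woodward cis-hydroxylation (I2, AgOAc, AcOH, then wet AcOH) should form the iodonium ion on the open α face; acetate opens it from the β face and the acetoxonium ion is hydrolysed to the β-cis hydroxy acetate F3. K2CO3 in MeOH gives the diol silyl ether F4, 2,2-dimethoxypropane/PPTS gives the acetonide silyl ether F5, and HF·pyridine returns the acetonide alcohol 10.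

3. Step 22. Discrimination between the two secondary hydroxyls may be poor, the acyl group may migrate between the cis oxygens, or the glutaconate may isomerise (E/Z or deconjugation) under DMAP. The fallback sets out from diol 30 and differentiates the hydroxyls by protection. 2-Chloro-1,1,1-trimethoxyethane with CSA gives the cyclic orthoester F6. Kinetic hydrolysis (aq. AcOH) should open it to the axial C6 chloroacetate F7 with C5–OH free. Esterification with 32 (DIC, cat. DMAP) gives the mixed diester F8, and thiourea (NaHCO3, EtOH) removes the chloroacetyl group selectively to give 33.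

Further compounds
F1 | step 18 | ring-contracted carboxylic acid (C1–H, C1 epimers) | CC[C@@H](C)[C@H]1C=C[C@H]2[C@@H]3OC(C)(C)O[C@@H]3C[C@@H](C)[C@@H]2C1C(=O)O
F2 | step 18 | C1-methylated quaternary acid (CH3 β, CO2H α) | CC[C@@H](C)[C@H]1C=C[C@H]2[C@@H]3OC(C)(C)O[C@@H]3C[C@@H](C)[C@@H]2[C@@]1(C)C(=O)O
F3 | step 6 | β-cis hydroxy acetate silyl ether (C6 acetate shown) | CON(C)C(=O)[C@@H]1[C@H](CO[Si](C)(C)C(C)(C)C)[C@H](O)[C@H](OC(C)=O)C[C@H]1C
F4 | step 6 | C5,C6-diol silyl ether | CON(C)C(=O)[C@@H]1[C@H](CO[Si](C)(C)C(C)(C)C)[C@H](O)[C@H](O)C[C@H]1C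
F5 | step 6 | C5,C6-acetonide silyl ether | CON(C)C(=O)[C@@H]1[C@H](CO[Si](C)(C)C(C)(C)C)[C@@H]2OC(C)(C)O[C@@H]2C[C@H]1C
F6 | step 22 | cyclic chloromethyl methoxy orthoester of diol 30 | CC[C@@H](C)[C@H]1C=C[C@H]2[C@@H]3OC(CCl)(OC)O[C@@H]3C[C@@H](C)[C@@H]2[C@@]1(C)C(=O)CCB1OC(C)(C)C(C)(C)O1
F7 | step 22 | C6 chloroacetate with free C5 OH | CC[C@@H](C)[C@H]1C=C[C@H]2[C@H](O)[C@H](OC(=O)CCl)C[C@@H](C)[C@@H]2[C@@]1(C)C(=O)CCB1OC(C)(C)C(C)(C)O1
F8 | step 22 | C5 glutaconate C6 chloroacetate diester | CC[C@@H](C)[C@H]1C=C[C@H]2[C@H](OC(=O)/C=C(\C)CC(=O)OC)[C@H](OC(=O)CCl)C[C@@H](C)[C@@H]2[C@@]1(C)C(=O)CCB1OC(C)(C)C(C)(C)O1
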